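The upper pyran ring is made from a 3-arylbenzofuran by inserting one aryl-bearing carbon. The chromenylium ion formed is then reduced stereoselectively to the trans-3,4-diarylchroman.

**Plan**
1. Cuts: upper C2–C3 and C3–C4 together (C3 is excised with ring B), then upper C4–lower C5', then lower C3–C1'.
2. Enabling feature: upper C3 is the only pyran atom that carries ring B, and its two ring bonds go to C2 and C4. Removing this C–aryl unit and joining C2 to C4 contracts the pyran to the furan of a 3-arylbenzofuran, in which O1, C2, C4, ring A and the lower unit are already connected.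
3. Forward, part 1: the purchased lower chromanone is α-arylated with a bromo/chloro ring-B' block and carried to the (3S)-isoflavan. Its chloride becomes a boronate, which is coupled with a benzofuran-3-yl triflate.
4. Forward, part 2: an aryl(chloro)carbene from the ring-B chlorodiazirine enlarges the furan to the 3,4-diarylchromenylium ring, the only ring made in the route. Hydride at C2, hydrogenation of C3=C4, inversion of C4 and debenzylation follow.
5. Stereochemistry: lower C3 (S) comes from Noyori transfer hydrogenation with dynamic kinetic resolution. Upper C3 (S) comes from Ir-catalysed asymmetric hydrogenation. Upper C4 (R) comes from base equilibration of the cis to the trans chroman.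

Key step: step 15

Numbering remark: "upper" is the isoflavan arylated at C4 (rings A, B). "Lower" is the isoflavan whose ring B' (C5') is bonded to upper C4.
Assumption: no rule predicts the sense of induction of the Ir–P,N catalyst on 23. The ligand antipode that gives (3S,4S)-24 is taken as identified in a small trial with both available antipodes.

**Step 1**
Reactants: 1 2-bromo-5-methoxyphenol
Product: 2 2-bromo-4-chloro-5-methoxyphenol
Conditions: NCS (1.05 equiv), MeCN, 0 °C to rt
Reagents that add atoms: N-chlorosuccinimide, O=C1CCC(=O)N1Cl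
Why: Electrophilic aromatic chlorination goes para to OH and ortho to OMe (the site between the two oxygens is crowded), and it is done now because halogenation of the finished isoflavan could not distinguish ring-B' C5' from the equally activated ring-A' C6.

**Step 2**
Reactants: 2 2-bromo-4-chloro-5-methoxyphenol
Product: 3 1-(benzyloxy)-2-bromo-4-chloro-5-methoxybenzene
Conditions: BnBr, K2CO3, DMF, rt
Reagents that add atoms: benzyl bromide, BrCc1ccccc1
Why: Williamson ether synthesis on a phenoxide, with no competing nucleophilic site.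

**Step 3**
Reactants: 4 7-hydroxychroman-4-one
Product: 5 7-(benzyloxy)chroman-4-one
Conditions: BnBr, K2CO3, acetone, reflux
Reagents that add atoms: benzyl bromide, BrCc1ccccc1
Why: Williamson ether synthesis, in which carbonate deprotonates only the vinylogous-acid phenol and not the ketone α-position.

**Step 4**
Reactants: 3 1-(benzyloxy)-2-bromo-4-chloro-5-methoxybenzene; 5 7-(benzyloxy)chroman-4-one
Product: 6 (±)-7-(benzyloxy)-3-[2-(benzyloxy)-5-chloro-4-methoxyphenyl]chroman-4-one
Conditions: Pd2(dba)3 (2.5 mol %), Xantphos (6 mol %), K3PO4, toluene, 100 °C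
Reagents that add atoms: none
Why: Palladium-catalysed ketone α-arylation (Buchwald–Hartwig type) is a known entry to isoflavanones from chroman-4-ones; oxidative addition takes C–Br and leaves the electron-rich C–Cl bond, phosphate limits retro-oxa-Michael opening, the ortho-benzyloxy group blocks a second arylation, and the new C3 centre is racemic and labile at this stage.

**Step 5**
Reactants: 6 (±)-isoflavanone
Product: 7 (3S,4S)-7-(benzyloxy)-3-[2-(benzyloxy)-5-chloro-4-methoxyphenyl]chroman-4-ol (cis)
Conditions: RuCl[(S,S)-TsDPEN](p-cymene) (2 mol %), HCO2H/Et3N, EtOAc, 40 °C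
Reagents that add atoms: none
Why: Noyori asymmetric transfer hydrogenation with dynamic kinetic resolution, in which C3 racemises through the enol, the (S,S)-catalyst forms the (4S)-benzylic alcohol (same aryl/alkyl discrimination as for 1-tetralone and chroman-4-one) and turns over only the enantiomer whose reacting carbonyl face lies anti to the 3-aryl group, so cis-(3S,4S) is set.

**Step 6**
Reactants: 7 (3S,4S)-isoflavan-4-ol
Product: 8 (3S)-7-(benzyloxy)-3-[2-(benzyloxy)-5-chloro-4-methoxyphenyl]chroman
Conditions: Et3SiH (4 equiv), TFA (5 equiv), CH2Cl2, −40 to 0 °C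
Reagents that add atoms: none
Why: Ionic (Kursanov–Parnes) deoxygenation, in which the C4 cation stabilised by the para 7-benzyloxy group is captured by excess silane at low temperature faster than it loses H3, so C3 keeps its configuration and remains (S) after the change of CIP priorities.

**Step 7**
Reactants: 8 (3S)-chloro-isoflavan
Product: 9 (3S)-7-(benzyloxy)-3-[2-(benzyloxy)-4-methoxy-5-(4,4,5,5-tetramethyl-1,3,2-dioxaborolan-2-yl)phenyl]chroman
Conditions: B2pin2, XPhos Pd G2 (3 mol %), KOAc, 1,4-dioxane, 100 °C
Reagents that add atoms: bis(pinacolato)diboron, CC1(C)OB(OC1(C)C)B1OC(C)(C)C(C)(C)O1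
Why: Miyaura borylation with a bulky biarylphosphine ligand is established for electron-rich ortho-alkoxy aryl chlorides and does not affect benzyl ethers or the stereocentre.

**Step 8**
Reactants: 10 6-hydroxybenzofuran-3(2H)-one
Product: 11 6-(benzyloxy)benzofuran-3(2H)-one
Conditions: BnBr, K2CO3, DMF, rt
Reagents that add atoms: benzyl bromide, BrCc1ccccc1
Why: Williamson ether synthesis at room temperature alkylates the acidic 6-OH before the C2 methylene can condense or be alkylated.

**Step 9**
Reactants: 11 6-(benzyloxy)benzofuran-3(2H)-one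
Product: 12 6-(benzyloxy)benzofuran-3-yl trifluoromethanesulfonate
Conditions: Tf2O, Et3N, CH2Cl2, −78 to 0 °C
Reagents that add atoms: triflic anhydride, O=S(=O)(OS(=O)(=O)C(F)(F)F)C(F)(F)F
Why: Enol triflation is driven by aromatisation to the benzofuran, since the ketone enolises readily to 3-hydroxybenzofuran, which is sulfonylated on oxygen.

**Step 10**
Reactants: 9 boronate; 12 benzofuran-3-yl triflate
Product: 13 6-(benzyloxy)-3-{4-(benzyloxy)-5-[(3S)-7-(benzyloxy)chroman-3-yl]-2-methoxyphenyl}benzofuran
Conditions: Pd(PPh3)4 (5 mol %), K3PO4, dioxane/H2O, 85 °C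
Reagents that add atoms: none
Why: Suzuki–Miyaura coupling of a heteroaryl triflate with an aryl pinacol boronate forms the bond that becomes upper C4–lower C5', at a position fixed by the chlorine placed in step 1.

**Step 11**
Reactants: 14 2-hydroxy-4-methoxybenzaldehyde
Product: 15 2-formyl-5-methoxyphenyl 4-methylbenzenesulfonate
Conditions: TsCl, Et3N, DMAP (cat.), CH2Cl2, 0 °C to rt
Reagents that add atoms: 4-toluenesulfonyl chloride, Cc1ccc(S(=O)(=O)Cl)cc1
Why: O-Sulfonylation of the phenol, where a tosylate is preferred to a benzyl ether because it has no O–CH2 bond next to the later carbene centre, withdraws electron density and withstands hypochlorite.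

**Step 12**
Reactants: 15 2-formyl-5-methoxyphenyl 4-methylbenzenesulfonate
Product: 17 2-cyano-5-methoxyphenyl 4-methylbenzenesulfonate, via aldoxime 16 (not isolated)
Conditions: NH2OH·HCl, HCO2Na, HCO2H, 100 °C
Reagents that add atoms: hydroxylamine hydrochloride, [NH3+]O.[Cl-]
Why: Oxime formation followed by acid-promoted dehydration in formic acid is a standard one-pot aldehyde-to-nitrile conversion, and the acidic medium leaves the aryl sulfonate intact.

**Step 13**
Reactants: 17 2-cyano-5-methoxyphenyl 4-methylbenzenesulfonate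
Product: 18 2-carbamimidoyl-5-methoxyphenyl 4-methylbenzenesulfonate hydrochloride
Conditions: AlMe3, NH4Cl, toluene, 0 to 80 °C; SiO2, CHCl3/MeOH work-up
Reagents that add atoms: ammonium chloride, [NH4+].[Cl-]
Why: Garigipati amidine synthesis, in which the Lewis-acidic aluminium amide adds to ortho-hindered nitriles that resist the Pinner reaction and does not attack the sulfonate as a lithium amide might.

**Step 14**
Reactants: 18 amidinium chloride
Product: 19 2-(3-chloro-3H-diazirin-3-yl)-5-methoxyphenyl 4-methylbenzenesulfonate
Conditions: aq NaOCl, LiCl, DMSO, 0 °C; extraction into Et2O/pentane, solvent change to DCE, kept cold and in solution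
Reagents that add atoms: sodium hypochlorite, [Na+].[O-]Cl; lithium chloride (shared chloride pool), [Li+].[Cl-]
Why: Graham oxidation, in which double N-chlorination, base-induced N–N closure and return of chloride to carbon give the 3-aryl-3-chlorodiazirine, while the tosyloxy group keeps the ring from being chlorinated and the diazirine from ionising.

**Step 15**
Reactants: 13 3-arylbenzofuran; 19 chlorodiazirine
Product: 22 7-(benzyloxy)-4-{4-(benzyloxy)-5-[(3S)-7-(benzyloxy)chroman-3-yl]-2-methoxyphenyl}-3-[4-methoxy-2-(tosyloxy)phenyl]chromenylium chloride, via arylchlorocarbene 20 (not isolated), via chlorocyclopropane adduct 21 (not isolated)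
Conditions: 19 (3 equiv, slow addition in DCE), 4 Å MS, MeCN/DCE, 60 °C, dark, Ar; precipitation with Et2O
Reagents that add atoms: none
Why: Proposed new method: heating 19 expels N2 and releases singlet aryl(chloro)carbene 20, whose empty p orbital is attacked by the furan C2=C3 bond of 13 (an aryl enol ether raised further in energy by the 6-benzyloxy group) in a concerted but asynchronous [2+1] addition that gives the 1-aryl-1-chlorocyclopropa[b]benzofuran 21. The large aryl group should sit exo and leave chloride endo, the geometry from which loss of chloride and disrotatory two-electron opening of the former C2–C3 bond occur together (Woodward–Hoffmann–DePuy rule) with a push from the O1 lone pair, and an exo-chloride adduct can still ionise stepwise because its cation is benzylic to an anisyl ring. Mode of closure: a three-membered ring is closed by cheletropic addition and then consumed in an electrocyclic five-to-six enlargement, so the only ring that remains is the pyrylium ring, the carbene carbon has become upper C3 with new bonds to C2 and C4, and aromatisation of the cation makes the sequence irreversible. The closest known reaction types are the Ciamician–Dennstedt-type insertion of chlorodiazirine-derived arylchlorocarbenes into indoles and pyrroles and the ring expansion of dihalocarbene adducts of benzofurans to 3-halochromenes; new here is an aryl carbyne equivalent acting on a benzofuran to give a cationic product. No stereocentre is formed (C2, C3 and C4 end up sp2) and lower C3 is a remote spectator. The carbene must prefer the hindered furan π bond over the alkoxybenzene rings and the benzylic ether C–H bonds: the enol-ether HOMO of 13 secures the first, and the ortho-tosyloxy group of 19 secures the rest, since it offers no O–CH2 group for 1,5-C–H insertion and offsets the para-methoxy donor so that the carbene stays electrophilic.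

**Step 16**
Reactants: 22 chromenylium chloride
Product: 23 2-[7-(benzyloxy)-4-{4-(benzyloxy)-5-[(3S)-7-(benzyloxy)chroman-3-yl]-2-methoxyphenyl}-2H-chromen-3-yl]-5-methoxyphenyl 4-methylbenzenesulfonate
Conditions: NaBH4, MeCN/THF, −20 to 0 °C
Reagents that add atoms: none
Why: Hydride addition to a benzopyrylium ion, known for isoflavylium salts to give isoflav-3-enes, goes to the unsubstituted oxocarbenium carbon C2 because C4 is shielded by its ortho-methoxyaryl group.

**Step 17**
Reactants: 23 3,4-diaryl-2H-chromene
Product: 24 2-[(3S,4S)-7-(benzyloxy)-4-{4-(benzyloxy)-5-[(3S)-7-(benzyloxy)chroman-3-yl]-2-methoxyphenyl}chroman-3-yl]-5-methoxyphenyl 4-methylbenzenesulfonate (cis)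
Conditions: [Ir(cod)(L*)]BArF (5 mol %, L* = 4-tert-butyl-2-(dialkylphosphinomethyl)oxazoline), H2 (100 bar), CH2Cl2, 40 °C
Reagents that add atoms: none
Why: Iridium–P,N-catalysed asymmetric hydrogenation of an unfunctionalised tetrasubstituted aryl olefin, in which syn delivery of H2 fixes the cis relationship and the ligand selects the face, making C3 (S) and C4 provisionally (S), while benzyl ethers and the tosylate are inert to the homogeneous catalyst.

**Step 18**
Reactants: 24 cis-chroman tosylate
Product: 26 (3S,4S)-7-(benzyloxy)-3-[2-(benzyloxy)-4-methoxyphenyl]-4-{4-(benzyloxy)-5-[(3S)-7-(benzyloxy)chroman-3-yl]-2-methoxyphenyl}chroman (cis), via cis-phenoxide 25 (not isolated)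
Conditions: KOH (powdered), DMSO/THF, 50 °C; then BnBr, rt
Reagents that add atoms: benzyl bromide, BrCc1ccccc1
Why: Saponification of the aryl sulfonate at sulfur followed by Williamson alkylation in the same flask replaces the base-labile group with a base-stable one, so no phenoxide sits beside C2–O or lowers the C4–H acidity in the next step, and any early C4 epimerisation is harmless.

**Step 19**
Reactants: 26 cis tetrabenzyl ether
Product: 27 (3S,4R)-7-(benzyloxy)-3-[2-(benzyloxy)-4-methoxyphenyl]-4-{4-(benzyloxy)-5-[(3S)-7-(benzyloxy)chroman-3-yl]-2-methoxyphenyl}chroman (trans)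
Conditions: KOtBu (3 equiv), degassed DMSO, Ar, 60 °C; H2O quench
Reagents that add atoms: none
Why: Base-mediated cis-to-trans isomerisation is known for 3,4-diarylchromans and 1,2-diaryltetralins: only the doubly benzylic C4–H is acidic enough for tert-butoxide in DMSO, and its carbanion is reprotonated under thermodynamic control with the aryl groups trans (C4 S to R), while the monobenzylic upper C3 and lower C3 are far weaker acids and keep their configuration.

**Step 20**
Reactants: 27 trans tetrabenzyl ether
Product: 28 (3S,4R)-3-(2-hydroxy-4-methoxyphenyl)-4-{4-hydroxy-5-[(3S)-7-hydroxychroman-3-yl]-2-methoxyphenyl}chroman-7-ol (CNP0152030.1)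
Conditions: H2 (1 atm), 10 % Pd/C, THF/MeOH, rt
Reagents that add atoms: none
Why: Catalytic hydrogenolysis cleaves the four aryl benzyl ethers under neutral conditions that spare the acid-sensitive C4–aryl bond, the non-benzylic C2–O bonds and all three stereocentres.

**Compound list**
1 | 2-bromo-5-methoxyphenol | COc1ccc(Br)c(O)c1 | starting material
2 | 2-bromo-4-chloro-5-methoxyphenol | COc1cc(O)c(Br)cc1Cl | intermediate
3 | 1-(benzyloxy)-2-bromo-4-chloro-5-methoxybenzene | COc1cc(OCc2ccccc2)c(Br)cc1Cl | intermediate
4 | 7-hydroxychroman-4-one | O=C1CCOc2cc(O)ccc12 | starting material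
5 | 7-(benzyloxy)chroman-4-one | O=C1CCOc2cc(OCc3ccccc3)ccc12 | intermediate
6 | (±)-7-(benzyloxy)-3-[2-(benzyloxy)-5-chloro-4-methoxyphenyl]chroman-4-one | COc1cc(OCc2ccccc2)c(C2COc3cc(OCc4ccccc4)ccc3C2=O)cc1Cl | intermediate
7 | (3S,4S)-cis-isoflavan-4-ol | COc1cc(OCc2ccccc2)c([C@H]2COc3cc(OCc4ccccc4)ccc3[C@H]2O)cc1Cl | intermediate
8 | (3S)-5'-chloro-isoflavan | COc1cc(OCc2ccccc2)c([C@H]2COc3cc(OCc4ccccc4)ccc3C2)cc1Cl | intermediate
9 | (3S)-isoflavan 5'-pinacol boronate | COc1cc(OCc2ccccc2)c([C@H]2COc3cc(OCc4ccccc4)ccc3C2)cc1B1OC(C)(C)C(C)(C)O1 | intermediate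
10 | 6-hydroxybenzofuran-3(2H)-one | O=C1COc2cc(O)ccc12 | starting material
11 | 6-(benzyloxy)benzofuran-3(2H)-one | O=C1COc2cc(OCc3ccccc3)ccc12 | intermediate
12 | 6-(benzyloxy)benzofuran-3-yl triflate | O=S(=O)(Oc1coc2cc(OCc3ccccc3)ccc12)C(F)(F)F | intermediate
13 | 3-arylbenzofuran carrying the (3S)-lower isoflavan | COc1cc(OCc2ccccc2)c([C@H]2COc3cc(OCc4ccccc4)ccc3C2)cc1-c1coc2cc(OCc3ccccc3)ccc12 | intermediate
14 | 2-hydroxy-4-methoxybenzaldehyde | COc1ccc(C=O)c(O)c1 | starting material
15 | 2-formyl-5-methoxyphenyl tosylate | COc1ccc(C=O)c(OS(=O)(=O)c2ccc(C)cc2)c1 | intermediate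
16 | (E)-aldoxime of 15 (not isolated) | COc1ccc(/C=N/O)c(OS(=O)(=O)c2ccc(C)cc2)c1 | intermediate
17 | 2-cyano-5-methoxyphenyl tosylate | COc1ccc(C#N)c(OS(=O)(=O)c2ccc(C)cc2)c1 | intermediate
18 | 2-carbamimidoyl-5-methoxyphenyl tosylate hydrochloride | COc1ccc(C(N)=[NH2+])c(OS(=O)(=O)c2ccc(C)cc2)c1.[Cl-] | intermediate
19 | 2-(3-chloro-3H-diazirin-3-yl)-5-methoxyphenyl tosylate | COc1ccc(C2(Cl)N=N2)c(OS(=O)(=O)c2ccc(C)cc2)c1 | intermediate
20 | [4-methoxy-2-(tosyloxy)phenyl]chlorocarbene (not isolated) | COc1ccc([C]Cl)c(OS(=O)(=O)c2ccc(C)cc2)c1 | intermediate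
21 | 1-chloro-1,6b-diaryl-1a,6b-dihydro-1H-cyclopropa[b]benzofuran adduct, cyclopropane centres undefined (not isolated) | COc1ccc(C2(Cl)C3Oc4cc(OCc5ccccc5)ccc4C23c2cc([C@H]3COc4cc(OCc5ccccc5)ccc4C3)c(OCc3ccccc3)cc2OC)c(OS(=O)(=O)c2ccc(C)cc2)c1 | intermediate
22 | 3,4-diaryl-7-(benzyloxy)chromenylium chloride | COc1ccc(-c2c[o+]c3cc(OCc4ccccc4)ccc3c2-c2cc([C@H]3COc4cc(OCc5ccccc5)ccc4C3)c(OCc3ccccc3)cc2OC)c(OS(=O)(=O)c2ccc(C)cc2)c1.[Cl-] | intermediate
23 | 3,4-diaryl-2H-chromene (tosylate) | COc1ccc(C2=C(c3cc([C@H]4COc5cc(OCc6ccccc6)ccc5C4)c(OCc4ccccc4)cc3OC)c3ccc(OCc4ccccc4)cc3OC2)c(OS(=O)(=O)c2ccc(C)cc2)c1 | intermediate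
24 | (3S,4S)-cis-3,4-diarylchroman (tosylate) | COc1ccc([C@H]2COc3cc(OCc4ccccc4)ccc3[C@H]2c2cc([C@H]3COc4cc(OCc5ccccc5)ccc4C3)c(OCc3ccccc3)cc2OC)c(OS(=O)(=O)c2ccc(C)cc2)c1 | intermediate
25 | potassium 2'-phenoxide of the (3S,4S)-cis chroman (not isolated) | COc1ccc([C@H]2COc3cc(OCc4ccccc4)ccc3[C@H]2c2cc([C@H]3COc4cc(OCc5ccccc5)ccc4C3)c(OCc3ccccc3)cc2OC)c([O-])c1.[K+] | intermediate
26 | (3S,4S)-cis tetrabenzyl ether | COc1ccc([C@H]2COc3cc(OCc4ccccc4)ccc3[C@H]2c2cc([C@H]3COc4cc(OCc5ccccc5)ccc4C3)c(OCc3ccccc3)cc2OC)c(OCc2ccccc2)c1 | intermediate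
27 | (3S,4R)-trans tetrabenzyl ether | COc1ccc([C@H]2COc3cc(OCc4ccccc4)ccc3[C@@H]2c2cc([C@H]3COc4cc(OCc5ccccc5)ccc4C3)c(OCc3ccccc3)cc2OC)c(OCc2ccccc2)c1 | intermediate
28 | CNP0152030.1, upper (3S,4R), lower (3S) | COc1ccc([C@H]2COc3cc(O)ccc3[C@@H]2c2cc([C@H]3COc4cc(O)ccc4C3)c(O)cc2OC)c(O)c1 | target

**Step count**
- Total: 20 steps.
- Longest linear sequence: 13 steps (1, 2, 4, 5, 6, 7, 10, 15, 16, 17, 18, 19, 20).

**Steps most likely to fail**

1. **Step 15.**
   - Risk: the carbene may be lost to azine formation with unreacted diazirine or to adventitious water. It may also add too slowly to the crowded trisubstituted furan bond, or attack an alkoxyarene ring.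
   - Fallback (known chemistry): it sets out from 1, 5 and 9 and rejoins the route at 26.
   - Phenol 1 is benzylated to 2-(benzyloxy)-1-bromo-4-methoxybenzene F1.
   - Ketone 5 is α-arylated with F1 under the conditions of step 4, giving (±)-7-(benzyloxy)-3-[2-(benzyloxy)-4-methoxyphenyl]chroman-4-one F2.
   - The potassium enolate of F2 (KHMDS, −78 °C) is trapped with PhNTf2 as 7-(benzyloxy)-3-[2-(benzyloxy)-4-methoxyphenyl]-2H-chromen-4-yl triflate F3.
   - Suzuki–Miyaura coupling of F3 with 9 gives the tetrabenzyl 3,4-diaryl-2H-chromene F4.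
   - Hydrogenation of F4 as in step 17 delivers 26 directly.

2. **Step 17.**
   - Risk: two ortho-substituted aryl groups on a tetrasubstituted olefin may stop catalyst turnover or erode facial selectivity. The acidic iridium hydrides may also protonate the chromene.
   - Fallback: it sets out from 23 and returns at 24, replacing catalyst control by ionic hydrogenation and separation.
   - TFA/Et3SiH in CH2Cl2 protonates C3, and silane captures the C4 diarylmethyl cation anti to the C3 aryl group, a mode known to give cis-vicinal diaryl heterocycles.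
   - Because lower C3 is already fixed, the two cis products are diastereomers: 24 and the (3R,4R,3''S)-cis chroman tosylate F5. They are separated by chromatography or crystallisation.

3. **Step 19.**
   - Risk: equilibration may stall because the donor-substituted, sterically twisted carbanion forms slowly. Long exposure may deprotonate benzyl ether CH2 groups, or C3–H with β-elimination of the aryloxide.
   - Fallback: it sets out from 26 and returns at 27, replacing the carbanion by a radical equilibration.
   - A catalytic arenethiyl radical (diphenyl disulfide, 400 nm light, benzene, rt) abstracts and returns hydrogen reversibly at the weakest C–H bond, the doubly benzylic C4–H.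
   - The stronger monobenzylic C–H bonds at upper C3 and lower C3 lie energetically uphill for this radical.
   - This fallback makes no compound outside the list (F0).

**Further compounds**
F1 | step 15 | 2-(benzyloxy)-1-bromo-4-methoxybenzene | COc1ccc(Br)c(OCc2ccccc2)c1
F2 | step 15 | (±)-7-(benzyloxy)-3-[2-(benzyloxy)-4-methoxyphenyl]chroman-4-one | COc1ccc(C2COc3cc(OCc4ccccc4)ccc3C2=O)c(OCc2ccccc2)c1
F3 | step 15 | 7-(benzyloxy)-3-[2-(benzyloxy)-4-methoxyphenyl]-2H-chromen-4-yl triflate | COc1ccc(C2=C(OS(=O)(=O)C(F)(F)F)c3ccc(OCc4ccccc4)cc3OC2)c(OCc2ccccc2)c1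
F4 | step 15 | tetrabenzyl 3,4-diaryl-2H-chromene | COc1ccc(C2=C(c3cc([C@H]4COc5cc(OCc6ccccc6)ccc5C4)c(OCc4ccccc4)cc3OC)c3ccc(OCc4ccccc4)cc3OC2)c(OCc2ccccc2)c1
F5 | step 17 | (3R,4R,3''S)-cis chroman tosylate | COc1ccc([C@@H]2COc3cc(OCc4ccccc4)ccc3[C@@H]2c2cc([C@H]3COc4cc(OCc5ccccc5)ccc4C3)c(OCc3ccccc3)cc2OC)c(OS(=O)(=O)c2ccc(C)cc2)c1
F0 | step 19 | none | none
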